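The readings were generated by integration on assumed constants.

Treat the stall in these runs as a race for the coupling partner.

the same everywhere: left-handed substrate 0.063 M; right-handed substrate 0.063 M; coupling partner 0.158 M; racemization catalyst 0.24 mM
- cedar: free catalyst 0.32 mM; run made earlier
- elm: free catalyst 1.3 mM; run made earlier
- flask: free catalyst 0.63 mM; time 80 min

| run | time / min | left-handed substrate / % | right-handed substrate / % | left-handed product / % |
|---|---|---|---|---|
| cedar | 4.00 | 48.7 | 48.2 | 1.2 |
| cedar | 12.0 | 46.5 | 49.7 | 5.1 |
| cedar | 25.0 | 45.4 | 46.9 | 6.9 |
| cedar | 30.0 | 45.3 | 45.8 | 7.6 |
| cedar | 50.0 | 44.0 | 45.5 | 9.2 |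
| cedar | 60.0 | 43.6 | 43.5 | 11.7 |
| cedar | 80.0 | 42.2 | 43.1 | 10.8 |
| elm | 6.00 | 43.6 | 46.8 | 10.5 |
| elm | 10.0 | 39.2 | 45.5 | 13.3 |
| elm | 15.0 | 35.4 | 43.0 | 17.6 |
| elm | 25.0 | 33.3 | 40.3 | 23.0 |
| elm | 30.0 | 34.7 | 38.3 | 25.1 |
| elm | 50.0 | 30.3 | 36.9 | 29.4 |
| elm | 80.0 | 30.7 | 34.6 | 31.1 |

(readings scatter by 1 percentage point)

- part of the left-handed substrate and right-handed substrate charged together that has reacted at 80 min
- excess of left-handed product over right-handed product in the product at 80 min
- excess of right-handed substrate over left-handed substrate among what is left of the two at 80 min

- free catalyst is single-handed; left-handed substrate and right-handed substrate are mirror images of each other, charged as a racemate, each of them at the stated concentration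
- the analysis behind the earlier runs scatters by 1 percentage point, standard deviation
- an excess is the difference of the two amounts in percent of their sum
- an excess is below zero if the other one leads

At 80.0 min cedar still holds 85.3% of its substrates and elm 65.3%, yet both curves have flattened. Suppose, then, that the coupling partner decays on its own clock while the coupling runs at a rate proportional to [free catalyst], [coupling partner] and [substrate]. Dividing one rate by the other and integrating over the life of the coupling partner gives a relation for c, the part reacted. The logarithm of charged over remaining substrate equals N times the part of the coupling partner not taken by coupling, and that part is σc short of the whole, with σ = 0.797. N is the reach, a Damköhler number: the coupling rate constant times [free catalyst] times the charged [coupling partner] times the coupling partner's lifetime, so at a fixed charge of coupling partner N per [free catalyst] should be one constant.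

Cedar's 14.7% reacted gives N = 0.180, or 0.563 /mM. Elm's 34.7% gives 0.589, or 0.453 /mM. The two differ by 0.110 /mM, a gap that a scatter of 1 percentage point per reading can produce on so small a c as cedar's, so one number serves, and I carry their mean, the reach per catalyst 0.508 /mM. The flask then has N = 0.320, and the relation gives c = 23.0%. Cedar's and elm's values taken singly give 21.2% to 24.9%. N says nothing of the two excesses.

The forecast, “Conversion rises less than proportionally with catalyst”, stands at 21.5% (18.5% to 25%), 76% and 3%.

The flask gives c = 22.9%, eP = 73.0% and eS = 2.86%. At 80.0 min the coupling partner, charged in excess, stands at 5.7% of its charge, less than the left-handed substrate at 75%: it is the limiting reagent. Put back through the relation, the flask's c returns a reach per catalyst of 0.504 /mM, beside the carried 0.508 /mM.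

    coupling partner → decomposed reagent (k = 0.0290 /min)
    coupling partner + free catalyst + right-handed substrate → free catalyst + right-handed product (k = 26.0 /M²/min)
    coupling partner → decomposition product (k = 1.40 × 10⁻⁴ /min)
    coupling partner + free catalyst + left-handed substrate → free catalyst + left-handed product (k = 180 /M²/min)
    left-handed substrate + racemization catalyst ⇌ right-handed substrate + racemization catalyst, rate k5*[racemization catalyst]*[left-handed substrate] forward; the back reaction follows from the equilibrium constant (k = 230 /M/min)
    2 racemization catalyst → spent catalyst (k = 70.0 /M/min)

With 0.0016 M of free catalyst, the carried 0.508 /mM gives N = 0.813 and c = 41.5%. That neighbour computes to 41.3%.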